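**Retrosynthetic overview**

1. Ring labels: ring A is the terminal benzoate, ring B the diaryl-ether resorcinol, ring C the central orcinol core. The last disconnection is global deprotection (two silyl ethers, four MOM ethers, two dimethyl acetals).
2. The strategy rests on the pattern of ring B: B5, between the B4 and B6 oxygens, carries the CH2 to ring C; B1, next to the B6 hydroxyl, carries the ring A ether oxygen; B2 carries a methyl. Each ring B is cut at B5–B6, B3–B4 and B1–B6 into an (aryloxyvinyl)ketene (B6, B3, B2, B1) and a siloxyalkyne (B5, B4).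
3. The ketene comes from acid chloride 20. This is made from methyl orsellinate (MOM ether, ortho-formylation) by O-alkylation with a 4-bromo-3-methylbut-2-enoate, acetalisation and ester cleavage, so the hindered aryl–oxygen bond is made by a simple SN2 reaction.
4. The ring C bis(siloxyalkyne) 10 comes from orcinol: MOM ether, dibromination beside the methyl, double propargylation, acetylide oxidation and O-silylation.
5. Order of ring formation: rings A and C are bought as arenes; both rings B are formed together, last, in step 14.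

Key step: step 14

**Assumptions**

- Step 9 gives both double-bond isomers; the E isomer is separated and carried. The Z isomer could be carried in the same way, because the geometry is erased in step 14.
- Intermediates 21–24 have no controlled enol ether geometry, and the sp3 centres of 22 and 24 form without control and vanish on aromatisation. Their SMILES carry no descriptors.

**Route**

Step 1
Reactants: 1 orcinol (5-methylbenzene-1,3-diol)
Product: 2 1,3-bis(methoxymethoxy)-5-methylbenzene
Conditions: MOMCl (2.5 equiv), i-Pr2NEt, CH2Cl2, 0 °C to rt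
Reagents that add atoms: chloromethyl methyl ether, COCCl
Why: Double O-alkylation of the phenols with the reactive α-chloro ether (MOM protection) should go cleanly, and the acetal ethers tolerate organolithiums and fluoride and fall in the final acid step.

Step 2
Reactants: 2 1,3-bis(methoxymethoxy)-5-methylbenzene
Product: 3 2,4-dibromo-1,5-bis(methoxymethoxy)-3-methylbenzene
Conditions: NBS (2.05 equiv), MeCN, 0 °C to rt
Reagents that add atoms: N-bromosuccinimide, O=C1CCC(=O)N1Br
Why: Electrophilic aromatic bromination should take the two carbons beside the methyl, each para to one and ortho to the other alkoxy group, in preference to the more shielded carbon between the two alkoxy groups, as in the dibromination of orcinol ethers.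

Step 3
Reactants: 3 2,4-dibromo-1,5-bis(methoxymethoxy)-3-methylbenzene
Product: 6 1,5-bis(methoxymethoxy)-3-methyl-2,4-bis[3-(trimethylsilyl)prop-2-yn-1-yl]benzene, via dilithioarene 4 (not isolated), via aryl bis-Grignard reagent 5 (not isolated)
Conditions: t-BuLi (4.2 equiv), THF, −78 °C; MgBr2·OEt2 (2.4 equiv), −78 to 0 °C; Me3SiC≡CCH2Br (2.6 equiv), CuBr·SMe2 (10 mol%), 0 °C to rt
Reagents that add atoms: 3-bromo-1-(trimethylsilyl)prop-1-yne, C[Si](C)(C)C#CCBr
Why: Double bromine–lithium exchange (each aryllithium chelated by its neighbouring MOM ether), transmetalation to magnesium and copper-catalysed substitution on the propargylic bromide should give the bis(propargyl)arene, the trimethylsilyl cap blocking attack at the alkyne terminus so that no allene forms.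

Step 4
Reactants: 6 1,5-bis(methoxymethoxy)-3-methyl-2,4-bis[3-(trimethylsilyl)prop-2-yn-1-yl]benzene
Product: 7 1,5-bis(methoxymethoxy)-3-methyl-2,4-di(prop-2-yn-1-yl)benzene
Conditions: K2CO3 (cat.), MeOH/THF, 0 °C to rt, short reaction time
Reagents that add atoms: none
Why: Methanolysis of the alkynyl–silicon bonds (protodesilylation) is fast under carbonate catalysis and, kept cold and short, should not isomerise the propargyl arene to the allene.

Step 5
Reactants: 7 1,5-bis(methoxymethoxy)-3-methyl-2,4-di(prop-2-yn-1-yl)benzene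
Product: 10 1,5-bis(methoxymethoxy)-3-methyl-2,4-bis{3-[(triisopropylsilyl)oxy]prop-2-yn-1-yl}benzene, via dilithium bis-acetylide 8 (not isolated), via dilithium bis-ynolate 9 (not isolated)
Conditions: n-BuLi (2.05 equiv), THF, −78 °C; t-BuOOLi (from t-BuOOH and LiN(SiMe3)2), −78 to 0 °C; TIPSOTf, −78 to 0 °C
Reagents that add atoms: tert-butyl hydroperoxide, CC(C)(C)OO; triisopropylsilyl trifluoromethanesulfonate, CC(C)[Si](OS(=O)(=O)C(F)(F)F)(C(C)C)C(C)C
Why: Julia oxidation of a lithium acetylide with lithium tert-butyl peroxide gives the ynolate, which the bulky silyl triflate should silylate on oxygen; this way is chosen over ester homologation because an arylacetate would enolise under carbenoid conditions.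

Step 6
Reactants: 11 methyl 2,4-dihydroxy-6-methylbenzoate
Product: 12 methyl 2-hydroxy-4-(methoxymethoxy)-6-methylbenzoate
Conditions: MOMCl (1.1 equiv), i-Pr2NEt, CH2Cl2, 0 °C
Reagents that add atoms: chloromethyl methyl ether, COCCl
Why: Selective O-alkylation should occur at the 4-hydroxyl, because the 2-hydroxyl is tied up in a hydrogen bond to the ester carbonyl and is less nucleophilic.

Step 7
Reactants: 12 methyl 2-hydroxy-4-(methoxymethoxy)-6-methylbenzoate
Product: 13 methyl 3-formyl-2-hydroxy-4-(methoxymethoxy)-6-methylbenzoate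
Conditions: MgCl2 (3 equiv), Et3N (6 equiv), (CH2O)n (10 equiv), MeCN, reflux; cold aq. NH4Cl work-up
Reagents that add atoms: paraformaldehyde (as formaldehyde), C=O
Why: In the magnesium-mediated ortho-formylation (Casnati–Skattebøl) the magnesium phenoxide delivers formaldehyde to the only free ortho carbon, C3, and hydride transfer to a second formaldehyde gives the aldehyde, so the regiochemistry is fixed by the substrate and the basic medium spares the MOM ether.

Step 8
Reactants: 14 3-methylbut-2-enoic acid
Product: 15 2-(trimethylsilyl)ethyl 3-methylbut-2-enoate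
Conditions: Me3SiCH2CH2OH, PPh3, DIAD, THF, 0 °C to rt
Reagents that add atoms: 2-(trimethylsilyl)ethanol, C[Si](C)(C)CCO
Why: Mitsunobu esterification uses the carboxylate as nucleophile and so avoids acyl activation, which could deconjugate the double bond through a vinylketene.

Step 9
Reactants: 15 2-(trimethylsilyl)ethyl 3-methylbut-2-enoate
Product: 16 2-(trimethylsilyl)ethyl (2E)-4-bromo-3-methylbut-2-enoate
Conditions: NBS (1.05 equiv), AIBN (cat.), PhCF3, reflux; E isomer separated by chromatography
Reagents that add atoms: N-bromosuccinimide, O=C1CCC(=O)N1Br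
Why: Wohl–Ziegler allylic bromination of a 3-methylbut-2-enoate takes a γ-methyl hydrogen, and the silylethyl ester has no competing allylic position, which an allyl ester would have.

Step 10
Reactants: 13 methyl 3-formyl-2-hydroxy-4-(methoxymethoxy)-6-methylbenzoate; 16 2-(trimethylsilyl)ethyl (2E)-4-bromo-3-methylbut-2-enoate
Product: 17 methyl 3-formyl-4-(methoxymethoxy)-6-methyl-2-({(2E)-2-methyl-4-oxo-4-[2-(trimethylsilyl)ethoxy]but-2-en-1-yl}oxy)benzoate
Conditions: K2CO3, DMF, rt
Reagents that add atoms: none
Why: Williamson ether synthesis of the acidic, doubly flanked phenol with a primary allylic bromide (SN2) should be efficient at room temperature, where carbonate does not deprotonate the γ-CH2 of the product.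

Step 11
Reactants: 17 the formyl ether ester
Product: 18 methyl 3-(dimethoxymethyl)-4-(methoxymethoxy)-6-methyl-2-({(2E)-2-methyl-4-oxo-4-[2-(trimethylsilyl)ethoxy]but-2-en-1-yl}oxy)benzoate
Conditions: HC(OMe)3, MeOH, PPTS (cat.), rt; Et3N quench
Reagents that add atoms: trimethyl orthoformate, COC(OC)OC; methanol, CO
Why: Acid-catalysed acetalisation driven by the orthoformate masks the aldehyde, which would otherwise be attacked by the γ-carbon when it is deprotonated in step 14, and mild pyridinium catalysis at room temperature should spare the aryl MOM ether.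

Step 12
Reactants: 18 the acetal ester
Product: 19 (2E)-4-[2-(dimethoxymethyl)-6-(methoxycarbonyl)-3-(methoxymethoxy)-5-methylphenoxy]-3-methylbut-2-enoic acid
Conditions: TBAF, THF, 0 °C to rt; AcOH to pH 5, cold rapid extraction
Reagents that add atoms: none
Why: Fluoride-induced fragmentation of the 2-(trimethylsilyl)ethyl ester frees the acid without touching the hindered aryl methyl ester, the MOM ether or the acetal, whereas an allyl ester would need zerovalent palladium, which could also ionise the allylic aryl ether.

Step 13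
Reactants: 19 the butenoic acid
Product: 20 (2E)-4-[2-(dimethoxymethyl)-6-(methoxycarbonyl)-3-(methoxymethoxy)-5-methylphenoxy]-3-methylbut-2-enoyl chloride
Conditions: 1-chloro-N,N,2-trimethylprop-1-en-1-amine (1.2 equiv), CH2Cl2, 0 °C to rt; concentrated and used at once
Reagents that add atoms: 1-chloro-N,N,2-trimethylprop-1-en-1-amine, CC(C)=C(Cl)N(C)C
Why: The Ghosez α-chloroenamine turns a carboxylic acid into its chloride under neutral conditions with only an inert amide as by-product, so no HCl reaches the acetal or MOM ether.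

Step 14
Reactants: 10 ring C bis(siloxyalkyne); 20 acid chloride (two molecules react)
Product: 25 protected pentamer bis(triisopropylsilyl ether), via aryloxyvinylketene 21 (not isolated), via bis-cyclobutenone 22 (not isolated), via bis-dienylketene 23 (not isolated), via bis-cyclohexadienone 24 (not isolated)
Conditions: 10 (1 equiv), Et3N (6 equiv), toluene, rt; 20 (3 equiv) in toluene added over 4 h; then 90 °C, 4 h
Reagents that add atoms: none
Why: Et3N removes HCl across the O–CH2–C=CH–COCl unit of 20 (a γ-hydrogen of the OCH2 group and the acyl chloride) to give the (aryloxyvinyl)ketene 21, whose carbonyl carbon is attacked by the CH2-bearing carbon of each siloxyalkyne in a [2+2] cycloaddition that gives the 3-siloxy-4-vinylcyclobutenone 22 and forms B5–B6 and B3–B4. On heating, 22 opens by conrotatory four-electron electrocyclic ring opening to the dienylketene 23, which closes each ring B by disrotatory six-electron electrocyclisation (B1–B6) to the cyclohexadienone 24, and this tautomerises to the phenol. The closest known reaction type is the Danheiser benzannulation of vinylketenes with triisopropylsiloxyalkynes, with the vinylketene made here by 1,4-dehydrochlorination of an unsaturated acid chloride as in ketene–siloxyalkyne cycloadditions. No stereocentre remains, since the sp3 carbons of 22 and 24 are lost on ring opening and aromatisation and the double-bond geometry of 20 and 21 is irrelevant. Three selectivities are needed: the orientation of the [2+2] step, fixed by the polarity of the siloxyalkyne (nucleophilic at the carbon remote from oxygen) and the ketene (electrophilic at the carbonyl carbon); deprotonation at OCH2 and not at the γ-methyl group, favoured because the electron-poor aryloxy group acidifies that CH2 and the diene formed is a conjugated enol ether; and capture of 21 before it dimerises, secured by slow addition of 20 to the alkyne. The aldehydes are masked as acetals so that the γ-carbon cannot add to an ortho-formyl group, and the new B6 hydroxyl is flanked on both sides and should escape acylation.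

Step 15
Reactants: 25 protected pentamer bis(triisopropylsilyl ether)
Product: 26 pentamer with free B4 and B6 hydroxyls (MOM ethers and acetals intact)
Conditions: TBAF, AcOH (1:1), THF, 0 °C, under argon
Reagents that add atoms: none
Why: Fluoride cleaves the aryl silyl ethers, and the acetic acid buffer keeps the electron-rich phenoxides protonated while leaving MOM ethers, acetals and the hindered methyl esters untouched.

Step 16
Reactants: 26 desilylated pentamer
Product: 27 praesorether G
Conditions: 2 M aq. HCl, MeOH/THF, rt to 40 °C, under argon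
Reagents that add atoms: water, O
Why: Acid-catalysed acetal cleavage removes the four MOM ethers (the methylene unit is carried off by methanol as dimethoxymethane, which limits re-attack on the electron-rich rings) and hydrolyses both dimethyl acetals to the aldehydes, and the hindered methyl esters and diarylmethane links should survive dilute acid.

**Compound list**

1 | orcinol (5-methylbenzene-1,3-diol) | Cc1cc(O)cc(O)c1 | starting material
2 | 1,3-bis(methoxymethoxy)-5-methylbenzene | COCOc1cc(C)cc(OCOC)c1 | intermediate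
3 | 2,4-dibromo-1,5-bis(methoxymethoxy)-3-methylbenzene | Cc1c(Br)c(OCOC)cc(OCOC)c1Br | intermediate
4 | 2,4-dilithio-1,5-bis(methoxymethoxy)-3-methylbenzene (not isolated) | Cc1c([Li])c(OCOC)cc(OCOC)c1[Li] | intermediate
5 | [4,6-bis(methoxymethoxy)-2-methyl-1,3-phenylene]bis(magnesium bromide) (not isolated) | Cc1c([Mg]Br)c(OCOC)cc(OCOC)c1[Mg]Br | intermediate
6 | 1,5-bis(methoxymethoxy)-3-methyl-2,4-bis[3-(trimethylsilyl)prop-2-yn-1-yl]benzene | Cc1c(CC#C[Si](C)(C)C)c(OCOC)cc(OCOC)c1CC#C[Si](C)(C)C | intermediate
7 | 1,5-bis(methoxymethoxy)-3-methyl-2,4-di(prop-2-yn-1-yl)benzene | Cc1c(CC#C)c(OCOC)cc(OCOC)c1CC#C | intermediate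
8 | dilithium bis-acetylide of 7 (not isolated) | Cc1c(CC#C[Li])c(OCOC)cc(OCOC)c1CC#C[Li] | intermediate
9 | dilithium 3,3'-[4,6-bis(methoxymethoxy)-2-methyl-1,3-phenylene]bis(prop-1-yn-1-olate) (not isolated) | Cc1c(CC#CO[Li])c(OCOC)cc(OCOC)c1CC#CO[Li] | intermediate
10 | 1,5-bis(methoxymethoxy)-3-methyl-2,4-bis{3-[(triisopropylsilyl)oxy]prop-2-yn-1-yl}benzene (ring C bis(siloxyalkyne)) | Cc1c(CC#CO[Si](C(C)C)(C(C)C)C(C)C)c(OCOC)cc(OCOC)c1CC#CO[Si](C(C)C)(C(C)C)C(C)C | intermediate
11 | methyl 2,4-dihydroxy-6-methylbenzoate | COC(=O)c1c(C)cc(O)cc1O | starting material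
12 | methyl 2-hydroxy-4-(methoxymethoxy)-6-methylbenzoate | COC(=O)c1c(C)cc(OCOC)cc1O | intermediate
13 | methyl 3-formyl-2-hydroxy-4-(methoxymethoxy)-6-methylbenzoate | COC(=O)c1c(C)cc(OCOC)c(C=O)c1O | intermediate
14 | 3-methylbut-2-enoic acid | CC(C)=CC(=O)O | starting material
15 | 2-(trimethylsilyl)ethyl 3-methylbut-2-enoate | CC(C)=CC(=O)OCC[Si](C)(C)C | intermediate
16 | 2-(trimethylsilyl)ethyl (2E)-4-bromo-3-methylbut-2-enoate | BrC/C(C)=C/C(=O)OCC[Si](C)(C)C | intermediate
17 | methyl 3-formyl-4-(methoxymethoxy)-6-methyl-2-({(2E)-2-methyl-4-oxo-4-[2-(trimethylsilyl)ethoxy]but-2-en-1-yl}oxy)benzoate | COC(=O)c1c(C)cc(OCOC)c(C=O)c1OC/C(C)=C/C(=O)OCC[Si](C)(C)C | intermediate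
18 | methyl 3-(dimethoxymethyl)-4-(methoxymethoxy)-6-methyl-2-({(2E)-2-methyl-4-oxo-4-[2-(trimethylsilyl)ethoxy]but-2-en-1-yl}oxy)benzoate | COC(=O)c1c(C)cc(OCOC)c(C(OC)OC)c1OC/C(C)=C/C(=O)OCC[Si](C)(C)C | intermediate
19 | (2E)-4-[2-(dimethoxymethyl)-6-(methoxycarbonyl)-3-(methoxymethoxy)-5-methylphenoxy]-3-methylbut-2-enoic acid | COC(=O)c1c(C)cc(OCOC)c(C(OC)OC)c1OC/C(C)=C/C(=O)O | intermediate
20 | (2E)-4-[2-(dimethoxymethyl)-6-(methoxycarbonyl)-3-(methoxymethoxy)-5-methylphenoxy]-3-methylbut-2-enoyl chloride | COC(=O)c1c(C)cc(OCOC)c(C(OC)OC)c1OC/C(C)=C/C(=O)Cl | intermediate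
21 | methyl 3-(dimethoxymethyl)-4-(methoxymethoxy)-6-methyl-2-[(2-methyl-4-oxobuta-1,3-dien-1-yl)oxy]benzoate (aryloxyvinylketene; not isolated) | COC(=O)c1c(C)cc(OCOC)c(C(OC)OC)c1OC=C(C)C=C=O | intermediate
22 | bis-cyclobutenone: ring C core with two CH2 groups, each on C2 of a 3-(triisopropylsilyloxy)cyclobut-2-en-1-one whose C4 carries the 1-methyl-2-(ring A oxy)vinyl group (not isolated) | Cc1c(CC2=C(O[Si](C(C)C)(C(C)C)C(C)C)C(C(C)=COc3c(C(OC)OC)c(OCOC)cc(C)c3C(=O)OC)C2=O)c(OCOC)cc(OCOC)c1CC1=C(O[Si](C(C)C)(C(C)C)C(C)C)C(C(C)=COc2c(C(OC)OC)c(OCOC)cc(C)c2C(=O)OC)C1=O | intermediate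
23 | bis-dienylketene: each arm CH2–C(=C=O)–C(OTIPS)=CH–C(CH3)=CH–O–ring A (not isolated) | Cc1c(CC(=C=O)C(O[Si](C(C)C)(C(C)C)C(C)C)=CC(C)=COc2c(C(OC)OC)c(OCOC)cc(C)c2C(=O)OC)c(OCOC)cc(OCOC)c1CC(=C=O)C(O[Si](C(C)C)(C(C)C)C(C)C)=CC(C)=COc1c(C(OC)OC)c(OCOC)cc(C)c1C(=O)OC | intermediate
24 | bis-cyclohexadienone: each arm a 6-(ring A oxy)-5-methyl-3-(triisopropylsilyloxy)cyclohexa-2,4-dien-1-one joined to the ring C CH2 at C2 (not isolated) | Cc1c(CC2=C(O[Si](C(C)C)(C(C)C)C(C)C)C=C(C)C(Oc3c(C(OC)OC)c(OCOC)cc(C)c3C(=O)OC)C2=O)c(OCOC)cc(OCOC)c1CC1=C(O[Si](C(C)C)(C(C)C)C(C)C)C=C(C)C(Oc2c(C(OC)OC)c(OCOC)cc(C)c2C(=O)OC)C1=O | intermediate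
25 | protected pentamer: rings B with free B6 hydroxyl and B4 triisopropylsilyl ether; ring C bis(MOM ether); rings A as MOM ether, dimethyl acetal and methyl ester | COC(=O)c1c(C)cc(OCOC)c(C(OC)OC)c1Oc1c(C)cc(O[Si](C(C)C)(C(C)C)C(C)C)c(Cc2c(OCOC)cc(OCOC)c(Cc3c(O[Si](C(C)C)(C(C)C)C(C)C)cc(C)c(Oc4c(C(OC)OC)c(OCOC)cc(C)c4C(=O)OC)c3O)c2C)c1O | intermediate
26 | desilylated pentamer: rings B with free B4 and B6 hydroxyls; MOM ethers and dimethyl acetals intact | COC(=O)c1c(C)cc(OCOC)c(C(OC)OC)c1Oc1c(C)cc(O)c(Cc2c(OCOC)cc(OCOC)c(Cc3c(O)cc(C)c(Oc4c(C(OC)OC)c(OCOC)cc(C)c4C(=O)OC)c3O)c2C)c1O | intermediate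
27 | praesorether G | COC(=O)c1c(C)cc(O)c(C=O)c1Oc1c(C)cc(O)c(Cc2c(O)cc(O)c(Cc3c(O)cc(C)c(Oc4c(C=O)c(O)cc(C)c4C(=O)OC)c3O)c2C)c1O | target

**Step count**

Total: 16 steps. Longest linear sequence: 9 steps (steps 6, 7, 10, 11, 12, 13, 14, 15, 16 from methyl 2,4-dihydroxy-6-methylbenzoate; the arm from 3-methylbut-2-enoic acid is equally long, and the ring C arm is 8 steps).

**Steps most likely to fail**

1. Step 14. The base may take a proton from the γ-methyl group instead of the OCH2 group, which would give a regioisomeric vinylketene and a wrong ring B pattern. The ketene may also dimerise before it meets the alkyne, or the second annulation may stall after the first. The fallback sets out from phenol 13 and makes the same ketene by a Wolff rearrangement, which involves no proton transfer. Addition–elimination of 13 to (E)-4-chloro-3-methylbut-3-en-2-one (K2CO3, DMF, rt) would give the β-aryloxy enone methyl 3-formyl-4-(methoxymethoxy)-6-methyl-2-{[(1E)-2-methyl-3-oxobut-1-en-1-yl]oxy}benzoate F1. Acetalisation as in step 11 would give the dimethyl acetal enone F2. Detrifluoroacetylative diazo transfer would follow: LiN(SiMe3)2 and CF3CO2CH2CF3 at −78 °C give the trifluoroacetyl diketone F3, and MsN3, Et3N, H2O in MeCN give the diazo ketone F4. Irradiation of F4 (2.5 equiv) with 10 in CH2Cl2, then heating at 80 °C, would trigger the photochemical Wolff rearrangement, in which the aryloxyvinyl group migrates to give ketene 21; the sequence then runs through 22–24 and comes back to the route at 25.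

2. Step 3. The second halogen–metal exchange may be incomplete, an aryl–metal bond may be quenched by proton transfer from the flanked methyl group, or the copper step may go by attack at the alkyne terminus and give allenes. The fallback sets out from dibromide 3 and makes both aryl–CH2 bonds by cross-coupling. Double Stille coupling with allyltributylstannane (Pd(PPh3)4, DMF, 100 °C) would give 1,5-bis(methoxymethoxy)-3-methyl-2,4-di(prop-2-en-1-yl)benzene F5. Oxidative cleavage (OsO4 cat., NaIO4, 2,6-lutidine, dioxane/H2O) would give 2,2'-[4,6-bis(methoxymethoxy)-2-methyl-1,3-phenylene]diacetaldehyde F6. Ohira–Bestmann homologation (dimethyl (1-diazo-2-oxopropyl)phosphonate, K2CO3, MeOH, 0 °C) would then give the bis(alkyne), and the fallback comes back to the route at 7.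

3. Step 5. One of the two acetylides may escape oxidation, the doubly activated CH2 may be deprotonated so that the propargyl unit isomerises to an allene, or silylation may go to carbon and give a silylketene. The fallback sets out from dibromide 3 and reaches the ynolate by ester homologation. Palladium-catalysed coupling with the Reformatsky reagent BrZnCH2CO2Et (Pd2(dba)3, Q-Phos, THF, 60 °C) would give diethyl 2,2'-[4,6-bis(methoxymethoxy)-2-methyl-1,3-phenylene]diacetate F7. Kowalski homologation would follow: lithium 2,2,6,6-tetramethylpiperidide is added to F7 and CH2Br2 at −78 °C, then LiN(SiMe3)2, to give the bis(dibromomethyl ketone) 3,3'-[4,6-bis(methoxymethoxy)-2-methyl-1,3-phenylene]bis(1,1-dibromopropan-2-one) F8 as its enolate. n-BuLi with warming to rt would then bring about bromine–lithium exchange and rearrangement to the bis-ynolate, so the fallback comes back to the route at 9, which TIPSOTf converts into 10 as in step 5.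

**Further compounds**

F1 | step 14 | methyl 3-formyl-4-(methoxymethoxy)-6-methyl-2-{[(1E)-2-methyl-3-oxobut-1-en-1-yl]oxy}benzoate | COC(=O)c1c(C)cc(OCOC)c(C=O)c1O/C=C(\C)C(C)=O
F2 | step 14 | methyl 3-(dimethoxymethyl)-4-(methoxymethoxy)-6-methyl-2-{[(1E)-2-methyl-3-oxobut-1-en-1-yl]oxy}benzoate | COC(=O)c1c(C)cc(OCOC)c(C(OC)OC)c1O/C=C(\C)C(C)=O
F3 | step 14 | methyl 3-(dimethoxymethyl)-4-(methoxymethoxy)-6-methyl-2-{[(1E)-6,6,6-trifluoro-2-methyl-3,5-dioxohex-1-en-1-yl]oxy}benzoate | COC(=O)c1c(C)cc(OCOC)c(C(OC)OC)c1O/C=C(\C)C(=O)CC(=O)C(F)(F)F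
F4 | step 14 | methyl 2-{[(1E)-4-diazo-2-methyl-3-oxobut-1-en-1-yl]oxy}-3-(dimethoxymethyl)-4-(methoxymethoxy)-6-methylbenzoate | COC(=O)c1c(C)cc(OCOC)c(C(OC)OC)c1O/C=C(\C)C(=O)C=[N+]=[N-]
F5 | step 3 | 1,5-bis(methoxymethoxy)-3-methyl-2,4-di(prop-2-en-1-yl)benzene | Cc1c(CC=C)c(OCOC)cc(OCOC)c1CC=C
F6 | step 3 | 2,2'-[4,6-bis(methoxymethoxy)-2-methyl-1,3-phenylene]diacetaldehyde | Cc1c(CC=O)c(OCOC)cc(OCOC)c1CC=O
F7 | step 5 | diethyl 2,2'-[4,6-bis(methoxymethoxy)-2-methyl-1,3-phenylene]diacetate | CCOC(=O)Cc1c(C)c(CC(=O)OCC)c(OCOC)cc1OCOC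
F8 | step 5 | 3,3'-[4,6-bis(methoxymethoxy)-2-methyl-1,3-phenylene]bis(1,1-dibromopropan-2-one) | Cc1c(CC(=O)C(Br)Br)c(OCOC)cc(OCOC)c1CC(=O)C(Br)Br
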